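Labdane numbering is used throughout: decalin C1–C10, side chain C11–C16 on C9, C17 on C8, C18 (CH2OH) and C19 (CH3) on C4, C20 on C10.
**Retrosynthesis:** remove the silyl group and the acetate. Cut C12–C13 (alkyl iodide + dienyl Grignard). Open ring B at C7–C8 (aldol condensation, with C8–O from an epoxide and C6–OH from the ketone). Then cut ring A at C5–C10 and C2–C3 in one stroke.
**Enabling feature:** in ring A the pairs C3/C5 (across quaternary C4) and C2/C10 (across C1) are each 1,3-related. C4 carries CH2OH beside ring carbon C3, so C3–O–C18 can be stored as a 3-methyloxetane. The C6 oxygen can be tied to a sulfur on C1, which makes C5=C6–O–S–C1=C10 a [3,3] array and afterwards turns C2 into a carbon nucleophile.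
**Forward order:** ynamide 3 (C3–C6, C18, C19) and vinyl sulfoxide 13 (C1, C2, C8–C12, C17, C20) are made separately and joined to ring A in step 8. The diene is then attached, ring B is closed, and C8 and C6 are adjusted.
**Stereochemistry:** sulfur of commercial menthyl sulfinate sets C10 and C5 ([3,3] chirality transfer). These set C4 (diastereoselective opening of the prochiral oxetane). C9 comes from equilibration, and C8 and C6 from substrate control in the trans-decalin.

Key step: step 8

Assumption: sulfur-to-carbon chirality transfer in step 8 proceeds through a chair transition state with the p-tolyl group pseudo-equatorial; the enantiomer of the menthyl sulfinate in step 6 is chosen so that C5 and C10 are formed as in the target.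

Step 1
Reactants: 1 3-ethynyl-3-methyloxetane; 2 N-methyl-p-toluenesulfonamide
Product: 3 ynamide N-methyl-N-[(3-methyloxetan-3-yl)ethynyl]-p-toluenesulfonamide
Conditions: CuCl2 (20 mol%), pyridine, Na2CO3, O2 (1 atm), toluene, 70 °C, 2 in excess, slow addition of 1
Reagents that add atoms: none
Why: Copper-catalysed aerobic oxidative N-alkynylation of a sulfonamide with a terminal alkyne is a standard ynamide synthesis, the 3,3-disubstituted oxetane tolerates the mildly basic medium, and no stereocentre is formed.

Step 2
Reactants: 4 2-acetylbutyrolactone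
Product: 5 3-(2-methyl-1,3-dioxolan-2-yl)oxolan-2-one (racemic)
Conditions: ethylene glycol, p-TsOH (cat.), toluene, reflux, Dean–Stark trap
Reagents that add atoms: ethylene glycol OCCO
Why: Acid-catalysed ketalisation with azeotropic removal of water masks the ketone (future C8) of the β-keto lactone and removes the acidity of C9–H; C9 stays racemic here.

Step 3
Reactants: 5 ketal lactone
Product: 6 3-(2-methyl-1,3-dioxolan-2-yl)oxolan-2-ol (racemic lactol)
Conditions: i-Bu2AlH (1.1 equiv), CH2Cl2, −78 °C; Rochelle salt work-up
Reagents that add atoms: none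
Why: Partial reduction of a γ-lactone with one equivalent of i-Bu2AlH stops at the lactol because the tetrahedral aluminium alkoxide is stable at −78 °C.

Step 4
Reactants: 6 lactol
Product: 7 3-(2-methyl-1,3-dioxolan-2-yl)pent-4-yn-1-ol (racemic)
Conditions: dimethyl (1-diazo-2-oxopropyl)phosphonate, K2CO3, MeOH, 23 °C
Reagents that add atoms: dimethyl (1-diazo-2-oxopropyl)phosphonate CC(=O)C(=[N+]=[N-])P(=O)(OC)OC
Why: Ohira–Bestmann (Seyferth–Gilbert) homologation of the open hydroxy aldehyde form of the lactol gives the terminal alkyne (C10≡C1) and frees the C12 alcohol.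

Step 5
Reactants: 7 alkynol
Product: 8 2-[5-(benzyloxy)pent-1-yn-3-yl]-2-methyl-1,3-dioxolane (racemic)
Conditions: NaH, BnBr, Bu4NI (cat.), THF, 0 → 23 °C
Reagents that add atoms: benzyl bromide BrCc1ccccc1
Why: Williamson etherification of the primary alkoxide is faster than any reaction at the much less acidic alkyne C–H and gives a group that survives organometallics and acid.

Step 6
Reactants: 8 benzyl ether; 9 menthyl p-toluenesulfinate of the enantiomeric series that gives 14 in step 8
Product: 11 alkynyl p-tolyl sulfoxide (1:1 at C9), via alkynylmagnesium bromide 10 (not isolated)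
Conditions: EtMgBr, THF, 0 → 40 °C; then 9, toluene, −20 °C; aqueous NH4Cl
Reagents that add atoms: none
Why: Andersen sulfoxide synthesis, in which the alkynyl Grignard reagent displaces menthoxide at sulfur with inversion, so the sulfinate gives the alkynyl sulfoxide as a single configuration at sulfur.

Step 7
Reactants: 11 alkynyl sulfoxide
Product: 13 tetrasubstituted (Z)-vinyl sulfoxide (R at C9), via vinylcopper 12 (not isolated)
Conditions: MeMgBr, CuBr·SMe2, THF, −40 °C; 11, −78 → −30 °C; then MeI, DMPU, −30 → 23 °C; chromatographic separation of the C9 epimers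
Reagents that add atoms: methylmagnesium bromide C[Mg]Br; iodomethane IC
Why: syn-Carbocupration of an alkynyl sulfoxide puts methyl (C20) on the β carbon C10 and copper on C1, alkylation of the vinylcopper with retention adds C2 and fixes C9 cis to sulfur, and the C9 epimers, now close to the sulfur stereocentre, are separated so that only the (R)-epimer, whose bulky dioxolane arm points away from the face that reacts in step 8, is carried on.

Step 8
Reactants: 3 ynamide; 13 vinyl sulfoxide
Product: 16 ring A vinyl sulfide triisopropylsilyl ether, via vinyl sulfide 14 (not isolated), via ring A alcohol 15 (not isolated)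
Conditions: HNTf2 (20 mol%), 4 Å MS, CH2Cl2 (0.01 M), −40 → 23 °C; then 2,6-lutidine, i-Pr3SiOTf, 0 °C
Reagents that add atoms: triisopropylsilyl trifluoromethanesulfonate CC(C)[Si](C(C)C)(C(C)C)OS(=O)(=O)C(F)(F)F
Why: Proposed new method: HNTf2 protonates ynamide 3 at C5, the sulfinyl oxygen of 13 adds to the keteniminium carbon C6 on the side of the C5 hydrogen, and the oxysulfonium ketene N,O-acetal undergoes a charge-accelerated [3,3]-sigmatropic shift through the array C5=C6–O–S–C1=C10 that forms C5–C10, turns the sulfoxide oxygen into the C6 carbonyl oxygen and leaves a thionium ion at C1, which loses a proton from the C2 methyl group to give vinyl sulfide 14 and returns the acid. The acid then activates the oxetane, the sulfur-activated terminus C2 opens it at one CH2 group (C3) to form C2–C3 and free the C18 alcohol, and loss of a C2 proton gives 15, which is silylated in the same flask. The closest known reaction types are, for the first bond, the acid-mediated union of ynamides with vinyl sulfoxides to 1,4-dicarbonyl compounds and the ketene lactonisation of vinyl sulfoxides (both sulfonium [3,3] shifts with sulfur-to-carbon chirality transfer, the latter also at β,β-disubstituted alkenes that become quaternary carbons), and, for the second, the acid-catalysed opening of 3,3-disubstituted oxetanes by silyl enol ethers, silyl ketene acetals and allylsilanes; new are the tetrasubstituted sulfoxide, the vinyl sulfide as carbon nucleophile and the coupling of both events. The first bond closes no ring, and ring A then closes in the 6-(enolendo)-exo-tet mode, whereas attack of C2 on an oxocarbenium ion from the dioxolane would be a disfavoured 5-(enolendo)-exo-trig closure. C10 and C5 are set by the chosen sulfur configuration in a chair transition state with the p-tolyl group pseudo-equatorial, by the (Z)-alkene geometry and by the keteniminium addition geometry, reinforced by the (R)-centre C9, and C4 is set because the breaking C3–O bond must lie anti to the incoming C2, which forces the CH2O arm equatorial and the C4 methyl axial in the chair that keeps the C10 methyl axial and the larger C9 and C6 groups equatorial. The step needs C-attack rather than O-attack on the oxetane and no oligomerisation, which the weakly basic N-sulfonyl carbonyl oxygen, the non-nucleophilic NTf2 anion, the steric shielding of a 3,3-disubstituted oxetane and high dilution should secure.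

Step 9
Reactants: 16 ring A vinyl sulfide
Product: 17 saturated ring A primary alcohol
Conditions: Raney nickel (W-2, excess), H2 (1 atm), EtOH, 23 → 50 °C
Reagents that add atoms: none
Why: Raney nickel hydrogenolysis of the vinylic C–S bond, hydrogenation of the ring A alkene and hydrogenolysis of the benzyl ether are standard, the ketal, silyl ether and sulfonamide are inert, and no stereocentre is touched because C1 and C2 become CH2.

Step 10
Reactants: 17 primary alcohol
Product: 18 primary iodide
Conditions: I2, PPh3, imidazole, CH2Cl2, 0 °C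
Reagents that add atoms: iodine [I][I]
Why: Appel-type iodination of the only free, unhindered primary alcohol (C12) proceeds under neutral conditions that leave ketal and silyl ether intact.

Step 11
Reactants: 18 iodide; 19 chloroprene (2-chlorobuta-1,3-diene)
Product: 21 diene acyl sulfonamide, via dienylmagnesium chloride 20 (not isolated)
Conditions: 19, Mg, ZnCl2 (cat.), THF, reflux; then 18, Li2CuCl4 (5 mol%), THF, −20 → 0 °C
Reagents that add atoms: none
Why: Copper-catalysed Kumada-type coupling of a primary alkyl iodide with buta-1,3-dien-2-ylmagnesium chloride is the standard entry to 2-alkylbuta-1,3-dienes, it forms C12–C13 before any C8 hydroxyl exists that could displace the iodide, and the very hindered acyl sulfonamide is not attacked at low temperature.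

Step 12
Reactants: 21 diene acyl sulfonamide
Product: 22 C6 methyl ketone
Conditions: MeLi (3 equiv), Et2O, −78 → 0 °C; aqueous NH4Cl
Reagents that add atoms: methyllithium [Li]C
Why: Nucleophilic acyl substitution on an N-sulfonyl amide, an activated amide whose sulfonamide anion is a good leaving group, delivers the methyl ketone (C7) with the small reagent MeLi while ketal, diene and silyl ether are inert.

Step 13
Reactants: 22 methyl ketone
Product: 24 trans-decalin enone (6-oxo-7-ene), via diketone 23 (not isolated)
Conditions: 1 M HCl, THF, 23 °C; then KOH, MeOH, 50 °C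
Reagents that add atoms: none
Why: Hydrolysis of the ketal and intramolecular aldol condensation of the 1,5-diketone join C7 to the less hindered C8 carbonyl to close ring B, while C9–H (α to C8=O, later γ to the enone) and C5–H equilibrate under base so that the side chain ends equatorial and the ring fusion trans.

Step 14
Reactants: 24 enone
Product: 25 7,8-epoxy ketone
Conditions: t-BuOOH, benzyltrimethylammonium hydroxide, THF, 0 → 23 °C
Reagents that add atoms: tert-butyl hydroperoxide CC(C)(C)OO
Why: Weitz–Scheffer nucleophilic epoxidation attacks only the enone, the peroxide adding to C8 from the face opposite the axial C20 methyl group, which sets the C8–O bond equatorial and C17 axial, and the electron-rich diene is inert to the nucleophilic oxidant.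

Step 15
Reactants: 25 epoxy ketone
Product: 26 8-hydroxy-6-ketone
Conditions: SmI2 (2.5 equiv), THF/MeOH, −90 °C
Reagents that add atoms: none
Why: SmI2 reduction of an α,β-epoxy ketone cleaves only the Cα–O bond (C7–O) through the ketyl and samarium enolate and gives the β-hydroxy ketone with C8 unchanged, cold enough to prevent retro-aldol cleavage.

Step 16
Reactants: 26 hydroxy ketone
Product: 27 6,8-diol (both hydroxyl groups equatorial)
Conditions: SmI2 (6 equiv), H2O (excess), THF, 23 °C
Reagents that add atoms: none
Why: Electron-transfer reduction with SmI2–H2O, like dissolving-metal reduction of hindered cyclohexanones flanked by axial methyl groups, should give the more stable equatorial alcohol because the oxygen–samarium group of the carbanion stage sits equatorial before protonation, and the unactivated diene is not reduced in the absence of an amine additive.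

Step 17
Reactants: 27 diol
Product: 28 6-acetate
Conditions: Ac2O, DMAP, pyridine, 23 °C
Reagents that add atoms: acetic anhydride CC(=O)OC(C)=O
Why: DMAP-catalysed acetylation takes the secondary C6 hydroxyl only, since the tertiary C8 hydroxyl is unreactive at room temperature and O18 is silylated.

Step 18
Reactants: 28 acetate
Product: 29 target CNP0312185.1
Conditions: HF·pyridine, pyridine, THF, 0 → 23 °C
Reagents that add atoms: none
Why: Fluoride-mediated desilylation in a weakly acidic medium frees the C18 alcohol without the base-induced 6→18 acetyl migration and without harm to the diene or the tertiary alcohol.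

Compound list
1 | 3-ethynyl-3-methyloxetane | C#CC1(C)COC1 | starting material
2 | N-methyl-p-toluenesulfonamide | CNS(=O)(=O)c1ccc(C)cc1 | starting material
3 | N-methyl-N-[(3-methyloxetan-3-yl)ethynyl]-p-toluenesulfonamide (ynamide; C5≡C6) | CN(C#CC1(C)COC1)S(=O)(=O)c1ccc(C)cc1 | intermediate
4 | 2-acetylbutyrolactone (3-acetyloxolan-2-one, racemic) | CC(=O)C1CCOC1=O | starting material
5 | 3-(2-methyl-1,3-dioxolan-2-yl)oxolan-2-one (racemic) | CC1(OCCO1)C1CCOC1=O | intermediate
6 | 3-(2-methyl-1,3-dioxolan-2-yl)oxolan-2-ol (racemic, anomer mixture) | CC1(OCCO1)C1CCOC1O | intermediate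
7 | 3-(2-methyl-1,3-dioxolan-2-yl)pent-4-yn-1-ol (racemic) | CC1(OCCO1)C(CCO)C#C | intermediate
8 | 2-[5-(benzyloxy)pent-1-yn-3-yl]-2-methyl-1,3-dioxolane (racemic) | CC1(OCCO1)C(CCOCc1ccccc1)C#C | intermediate
9 | menthyl p-toluenesulfinate (one enantiomer of the crystalline diastereomer; hand of 9 and of the sulfur in 11–13 not drawn) | CC(C)C1CCC(C)CC1OS(=O)c1ccc(C)cc1 | starting material
10 | bromomagnesium acetylide of 8 | CC1(OCCO1)C(CCOCc1ccccc1)C#C[Mg]Br | intermediate
11 | alkynyl p-tolyl sulfoxide of 8, 1:1 epimers at C9 | CC1(OCCO1)C(CCOCc1ccccc1)C#CS(=O)c1ccc(C)cc1 | intermediate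
12 | α-sulfinyl vinylcopper, C20 methyl on C10 cis to copper, C9 cis to sulfur | CC1(OCCO1)C(CCOCc1ccccc1)/C(C)=C([Cu])\S(=O)c1ccc(C)cc1 | intermediate
13 | (Z)-tetrasubstituted vinyl p-tolyl sulfoxide, C1 bearing CH3 (C2), C10 bearing CH3 (C20) and C9; (R) at C9 | CC1(OCCO1)[C@H](CCOCc1ccccc1)/C(C)=C(C)\S(=O)c1ccc(C)cc1 | intermediate
14 | open-chain N-methyl-N-tosyl amide: C5 bears the 3-methyloxetan-3-yl group, C10 bears CH3, 1-(p-tolylthio)vinyl and the C9 arm; C5 and C10 as in the target, C9 (R) | CC1(OCCO1)[C@H](CCOCc1ccccc1)[C@](C)(C(=C)Sc1ccc(C)cc1)[C@H](C(=O)N(C)S(=O)(=O)c1ccc(C)cc1)C1(C)COC1 | intermediate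
15 | ring A cyclohexene with C1 p-tolylthio (C1=C2), C4 axial CH3 and equatorial CH2OH, C5 equatorial acyl sulfonamide, C10 axial CH3; C4, C5, C10 as in the target, C9 (R) | CC1(OCCO1)[C@H](CCOCc1ccccc1)[C@]1(C)C(Sc2ccc(C)cc2)=CC[C@](C)(CO)[C@H]1C(=O)N(C)S(=O)(=O)c1ccc(C)cc1 | intermediate
16 | O18-triisopropylsilyl ether of 15 | CC1(OCCO1)[C@H](CCOCc1ccccc1)[C@]1(C)C(Sc2ccc(C)cc2)=CC[C@](C)(CO[Si](C(C)C)(C(C)C)C(C)C)[C@H]1C(=O)N(C)S(=O)(=O)c1ccc(C)cc1 | intermediate
17 | saturated ring A compound with free C12 alcohol (sulfur and benzyl removed) | CC1(OCCO1)[C@H](CCO)[C@]1(C)CCC[C@](C)(CO[Si](C(C)C)(C(C)C)C(C)C)[C@H]1C(=O)N(C)S(=O)(=O)c1ccc(C)cc1 | intermediate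
18 | C12 iodide of 17 | CC1(OCCO1)[C@H](CC[I])[C@]1(C)CCC[C@](C)(CO[Si](C(C)C)(C(C)C)C(C)C)[C@H]1C(=O)N(C)S(=O)(=O)c1ccc(C)cc1 | intermediate
19 | chloroprene (2-chlorobuta-1,3-diene) | C=CC(Cl)=C | starting material
20 | buta-1,3-dien-2-ylmagnesium chloride | C=CC(=C)[Mg]Cl | intermediate
21 | ring A acyl sulfonamide with the complete C11–C16 diene side chain | CC1(OCCO1)[C@H](CCC(=C)C=C)[C@]1(C)CCC[C@](C)(CO[Si](C(C)C)(C(C)C)C(C)C)[C@H]1C(=O)N(C)S(=O)(=O)c1ccc(C)cc1 | intermediate
22 | C6 methyl ketone (acetyl on C5), C8 still ketalised | CC1(OCCO1)[C@H](CCC(=C)C=C)[C@]1(C)CCC[C@](C)(CO[Si](C(C)C)(C(C)C)C(C)C)[C@H]1C(C)=O | intermediate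
23 | 1,5-diketone (C6 and C8 methyl ketones), C9 epimerising | CC(=O)C(CCC(=C)C=C)[C@]1(C)CCC[C@](C)(CO[Si](C(C)C)(C(C)C)C(C)C)[C@H]1C(C)=O | intermediate
24 | trans-decalin enone, 6-oxo, C7=C8 with C17 on C8, side chain equatorial on C9; C4, C5, C9, C10 as in the target | C=CC(=C)CC[C@H]1[C@]2(C)CCC[C@](C)(CO[Si](C(C)C)(C(C)C)C(C)C)[C@H]2C(=O)C=C1C | intermediate
25 | 7,8-epoxy-6-ketone, epoxide on the face opposite C20 | C=CC(=C)CC[C@H]1[C@]2(C)CCC[C@](C)(CO[Si](C(C)C)(C(C)C)C(C)C)[C@H]2C(=O)[C@@H]2O[C@]12C | intermediate
26 | 8-hydroxy-6-ketone (8-OH equatorial, C17 axial) | C=CC(=C)CC[C@H]1[C@]2(C)CCC[C@](C)(CO[Si](C(C)C)(C(C)C)C(C)C)[C@H]2C(=O)C[C@]1(C)O | intermediate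
27 | 6,8-diol, both hydroxyl groups equatorial | C=CC(=C)CC[C@H]1[C@]2(C)CCC[C@](C)(CO[Si](C(C)C)(C(C)C)C(C)C)[C@H]2[C@H](O)C[C@]1(C)O | intermediate
28 | 6-acetate of 27 | C=CC(=C)CC[C@H]1[C@]2(C)CCC[C@](C)(CO[Si](C(C)C)(C(C)C)C(C)C)[C@H]2[C@H](OC(C)=O)C[C@]1(C)O | intermediate
29 | (4S,5S,6R,8S,9S,10R)-6-acetoxylabda-13(16),14-diene-8,18-diol (CNP0312185.1) | C=CC(=C)CC[C@H]1[C@]2(C)CCC[C@](C)(CO)[C@H]2[C@H](OC(C)=O)C[C@]1(C)O | target

Total step count: 18. Longest linear sequence: 17 steps (steps 2–18, from 4).

Steps most likely to fail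

**Step 8 (the labelled step).**
- What may go wrong: the congested [3,3] shift may lose to oxygen transfer from sulfur to the keteniminium ion. The cascade may also stall after the first bond, through hydrolysis of the thionium ion, acid-induced oligomerisation of the oxetane, or its opening by oxygen instead of carbon.
- Fallback: it sets out from 3 and 13 and returns at 17, and makes each bond by a known reaction type. The union is run in its known hydrolytic form (HNTf2, 1 equiv, CH2Cl2, −40 °C, then aqueous NaHCO3) to give the 1,4-dicarbonyl compound, C1 methyl ketone F1. i-Pr3SiOTf and Et3N give the only possible silyl enol ether F2, because C10 is quaternary. Catalytic LiNTf2 or HNTf2 lets the silyl enol ether open the oxetane with silyl transfer to oxygen, the same chair argument setting C4, to give ring A ketone F3. KN(SiMe3)2 and PhNTf2 give enol triflate F4. Hydrogenation (H2, PtO2, then Pd/C, EtOH) reduces the enol triflate to CH2–CH2 and cleaves the benzyl ether to give 17.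

**Step 16.**
- What may go wrong: slow electron transfer to the hindered ketone, poor facial selectivity at the protonation stage, or partial reduction of the diene.
- Fallback: it sets out from 26 and returns at 27. NaBH4 in MeOH delivers hydride from the open face and gives the axial 6-epimeric alcohol F5. Meerwein–Ponndorf–Verley/Oppenauer equilibration (Al(Oi-Pr)3, i-PrOH, trace acetone, reflux) then converts it through reversible hydride transfer into the more stable equatorial alcohol 27.

**Step 12.**
- What may go wrong: attack of MeLi at sulfur with N–S cleavage, or no addition at the very hindered C6 carbonyl.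
- Fallback: it sets out from 21 and returns at 22. The smaller hydride reagent i-Bu2AlH (CH2Cl2, −78 °C) reduces the acyl sulfonamide to aldehyde F6. MeMgBr adds to give secondary alcohol F7. Dess–Martin periodinane then gives 22.

Further compounds
F1 | step 8 | 1,4-dicarbonyl compound: analogue of 14 with an acetyl group (C1 ketone, C2 methyl) on C10 in place of the thiovinyl group | CC1(OCCO1)[C@H](CCOCc1ccccc1)[C@](C)(C(C)=O)[C@H](C(=O)N(C)S(=O)(=O)c1ccc(C)cc1)C1(C)COC1
F2 | step 8 | triisopropylsilyl enol ether of F1 (C1(OSi)=C2H2) | CC1(OCCO1)[C@H](CCOCc1ccccc1)[C@](C)(C(=C)O[Si](C(C)C)(C(C)C)C(C)C)[C@H](C(=O)N(C)S(=O)(=O)c1ccc(C)cc1)C1(C)COC1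
F3 | step 8 | ring A C1 ketone with O18 triisopropylsilyl ether; C4, C5, C10 as in the target | CC1(OCCO1)[C@H](CCOCc1ccccc1)[C@]1(C)C(=O)CC[C@](C)(CO[Si](C(C)C)(C(C)C)C(C)C)[C@H]1C(=O)N(C)S(=O)(=O)c1ccc(C)cc1
F4 | step 8 | C1 enol triflate of F3 (C1=C2) | CC1(OCCO1)[C@H](CCOCc1ccccc1)[C@]1(C)C(OS(=O)(=O)C(F)(F)F)=CC[C@](C)(CO[Si](C(C)C)(C(C)C)C(C)C)[C@H]1C(=O)N(C)S(=O)(=O)c1ccc(C)cc1
F5 | step 16 | 6-epimer of 27 (axial 6-hydroxyl) | C=CC(=C)CC[C@H]1[C@]2(C)CCC[C@](C)(CO[Si](C(C)C)(C(C)C)C(C)C)[C@H]2[C@@H](O)C[C@]1(C)O
F6 | step 12 | C6 aldehyde (formyl on C5) corresponding to 21 | CC1(OCCO1)[C@H](CCC(=C)C=C)[C@]1(C)CCC[C@](C)(CO[Si](C(C)C)(C(C)C)C(C)C)[C@H]1C=O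
F7 | step 12 | C6 secondary alcohol (1-hydroxyethyl on C5, epimer mixture at C6) | CC1(OCCO1)[C@H](CCC(=C)C=C)[C@]1(C)CCC[C@](C)(CO[Si](C(C)C)(C(C)C)C(C)C)[C@H]1C(C)O
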